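**Assumption:** 1 and 3 are bought as their benzyl ethers, and the carbinol centre of 6 (and C4 of 8) is carried as an epimer mixture because it is ionised in step 5.

## Retrosynthetic overview

- 11 ⇐ 10 by NaBH4 reduction of the lower C4 ketone to the 3,4-trans diol; 10 ⇐ 9 by global debenzylation.
- 9 ⇐ oxirane ketone 5 + oxirane alcohol 6 in one acid cascade: both pyran rings (ring C of each unit) close by 6-endo oxirane opening, then the C4(upper)–C2'(lower ring B) bond forms.
- 6 ⇐ 5 (NaBH4); 5 ⇐ chalcone 4 by Juliá–Colonna epoxidation, which sets all absolute stereochemistry; 4 ⇐ 2 + 3 (aldol condensation).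
- Ring order: the four arene rings are bought; the two rings C are formed together in step 5.

## Route

Step 1
Reactants: 1 1-[4-(benzyloxy)-2-hydroxyphenyl]ethan-1-one
Product: 2 1-[4-(benzyloxy)-2-(methoxymethoxy)phenyl]ethan-1-one
Conditions: NaH, MOMCl, DMF, 0 °C → rt
Reagents that add atoms: chloromethyl methyl ether, COCCl
Why: Williamson O-alkylation of the chelated phenoxide masks the 2-OH so that the later base-mediated epoxidation cannot run into Algar–Flynn–Oyamada cyclisation.

Step 2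
Reactants: 2 1-[4-(benzyloxy)-2-(methoxymethoxy)phenyl]ethan-1-one; 3 3,4,5-tris(benzyloxy)benzaldehyde
Product: 4 (E)-2'-(methoxymethoxy)-4',3,4,5-tetrakis(benzyloxy)chalcone
Conditions: KOH, EtOH/THF, rt, 24 h
Reagents that add atoms: none
Why: Claisen–Schmidt aldol condensation with a non-enolisable aldehyde gives the thermodynamic (E)-enone only.

Step 3
Reactants: 4 (E)-chalcone
Product: 5 (2R,3S)-chalcone epoxide (αR,βS oxirane ketone)
Conditions: poly-L-leucine (cat.), urea·H2O2, DBU, THF, rt; recrystallise to raise ee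
Reagents that add atoms: hydrogen peroxide, used as its urea adduct, OO
Why: Juliá–Colonna epoxidation; hydroperoxide adds to the enone bound to the helical poly-L-amino acid and delivers the trans-(αR,βS) epoxide, the sense known for 2'-alkoxychalcones.

Step 4
Reactants: 5 (2R,3S)-chalcone epoxide (about one quarter of the batch)
Product: 6 (2S,3S)-oxiranyl aryl carbinol (epoxy alcohol, carbinol epimers)
Conditions: NaBH4, MeOH/THF, 0 °C
Reagents that add atoms: none
Why: Chemoselective borohydride 1,2-reduction of the aryl ketone leaves the oxirane intact (the oxirane descriptor changes from 2R to 2S only through CIP priorities), and the new carbinol centre need not be controlled.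

Step 5
Reactants: 6 (2S,3S)-oxiranyl aryl carbinol (1 equiv, added slowly); 5 (2R,3S)-chalcone epoxide (3 equiv)
Product: 9 octa-O-benzyl robinetinidol-(4α→2')-dihydrorobinetin, via tetra-O-benzyl dihydrorobinetin 7 (not isolated), via tetra-O-benzyl leucorobinetinidin 8 (not isolated)
Conditions: TfOH (10 mol %), H2O (3 equiv), 1,1,1,3,3,3-hexafluoropropan-2-ol/CH2Cl2 1:4, −20 → 0 °C; Et3N quench
Reagents that add atoms: none
Why: Proposed new method: TfOH in the fluorinated alcohol ionises the benzylic C–O bond of each oxirane and the ortho oxygen (as OMOM, which then sheds CH2=OMe+ to water, or as the freed phenol) closes the six-membered ring by 6-endo attack with inversion at C2 and retention at C3, turning 5 into the (2R,3R)-trans-dihydroflavonol 7 and 6 into the (2R,3S)-2,3-trans-flavan-3,4-diol 8; 8 then loses water to the flavan-4-yl cation stabilised by O1 and 7-OBn (the same cyclic cation results if 6 first forms an ortho-quinone methide whose oxygen opens the oxirane), and this cation is attacked anti to the 3-OH (4α, 3,4-trans, 4S) by C2' of ring B of 7, the only activated arene of 7 because its ring A is a vinylogous ester; the closest known reactions are the acid- or AgBF4-induced cyclisation of 2'-hydroxychalcone epoxide derivatives to dihydroflavonols and the Lewis-acid Friedel–Crafts coupling of flavan-3,4-diols with phenolic nucleophiles.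

Step 6
Reactants: 9 octa-O-benzyl robinetinidol-(4α→2')-dihydrorobinetin
Product: 10 robinetinidol-(4α→2')-dihydrorobinetin
Conditions: H2 (1 atm), Pd(OH)2/C, THF/MeOH, rt; filter under Ar
Reagents that add atoms: none
Why: Hydrogenolysis of the eight aryl benzyl ethers under neutral conditions leaves the vinylogous-ester ketone, the C4–C2' diaryl bond and all five stereocentres untouched.

Step 7
Reactants: 10 robinetinidol-(4α→2')-dihydrorobinetin
Product: 11 robinetinidol-(4α→2')-leucorobinetinidin (target)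
Conditions: NaBH4 (excess), EtOH, 0 °C, Ar; AcOH to pH 6; Sephadex LH-20
Reagents that add atoms: none
Why: Borohydride reduction of the dihydroflavonol carbonyl by axial attack on the half-chair with equatorial 2-aryl and 3-OH gives the equatorial 4-OH, the 2,3-trans-3,4-trans (4R) diol, as in the standard conversion of (2R,3R)-dihydroflavonols into leucoanthocyanidins.

## Compound list

1 | 1-[4-(benzyloxy)-2-hydroxyphenyl]ethan-1-one | CC(=O)c1ccc(OCc2ccccc2)cc1O | starting material
2 | 1-[4-(benzyloxy)-2-(methoxymethoxy)phenyl]ethan-1-one | CC(=O)c1ccc(OCc2ccccc2)cc1OCOC | intermediate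
3 | 3,4,5-tris(benzyloxy)benzaldehyde | O=Cc1cc(OCc2ccccc2)c(OCc2ccccc2)c(OCc2ccccc2)c1 | starting material
4 | (E)-1-[4-(benzyloxy)-2-(methoxymethoxy)phenyl]-3-[3,4,5-tris(benzyloxy)phenyl]prop-2-en-1-one | COCOc1cc(OCc2ccccc2)ccc1C(=O)/C=C/c1cc(OCc2ccccc2)c(OCc2ccccc2)c(OCc2ccccc2)c1 | intermediate
5 | [4-(benzyloxy)-2-(methoxymethoxy)phenyl]{(2R,3S)-3-[3,4,5-tris(benzyloxy)phenyl]oxiran-2-yl}methanone | COCOc1cc(OCc2ccccc2)ccc1C(=O)[C@@H]1O[C@H]1c1cc(OCc2ccccc2)c(OCc2ccccc2)c(OCc2ccccc2)c1 | intermediate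
6 | (RS)-[4-(benzyloxy)-2-(methoxymethoxy)phenyl]{(2S,3S)-3-[3,4,5-tris(benzyloxy)phenyl]oxiran-2-yl}methanol, carbinol epimers | COCOc1cc(OCc2ccccc2)ccc1C(O)[C@@H]1O[C@H]1c1cc(OCc2ccccc2)c(OCc2ccccc2)c(OCc2ccccc2)c1 | intermediate
7 | (2R,3R)-7-(benzyloxy)-3-hydroxy-2-[3,4,5-tris(benzyloxy)phenyl]-2,3-dihydro-4H-chromen-4-one | O=C1c2ccc(OCc3ccccc3)cc2O[C@H](c2cc(OCc3ccccc3)c(OCc3ccccc3)c(OCc3ccccc3)c2)[C@H]1O | intermediate (not isolated)
8 | (2R,3S,4RS)-7-(benzyloxy)-2-[3,4,5-tris(benzyloxy)phenyl]-3,4-dihydro-2H-chromene-3,4-diol | OC1c2ccc(OCc3ccccc3)cc2O[C@H](c2cc(OCc3ccccc3)c(OCc3ccccc3)c(OCc3ccccc3)c2)[C@H]1O | intermediate (not isolated)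
9 | (2R,3R)-7-(benzyloxy)-2-{3,4,5-tris(benzyloxy)-2-[(2R,3S,4S)-7-(benzyloxy)-3-hydroxy-2-[3,4,5-tris(benzyloxy)phenyl]-3,4-dihydro-2H-chromen-4-yl]phenyl}-3-hydroxy-2,3-dihydro-4H-chromen-4-one | c1ccccc1COc1ccc2c(c1)O[C@H](c1cc(OCc3ccccc3)c(OCc3ccccc3)c(OCc3ccccc3)c1)[C@@H](O)[C@@H]2c1c([C@H]2Oc3cc(OCc4ccccc4)ccc3C(=O)[C@@H]2O)cc(OCc2ccccc2)c(OCc2ccccc2)c1OCc1ccccc1 | intermediate
10 | (2R,3R)-3,7-dihydroxy-2-{3,4,5-trihydroxy-2-[(2R,3S,4S)-3,7-dihydroxy-2-(3,4,5-trihydroxyphenyl)-3,4-dihydro-2H-chromen-4-yl]phenyl}-2,3-dihydro-4H-chromen-4-one | Oc1ccc2c(c1)O[C@H](c1cc(O)c(O)c(O)c1)[C@@H](O)[C@@H]2c1c([C@H]2Oc3cc(O)ccc3C(=O)[C@@H]2O)cc(O)c(O)c1O | intermediate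
11 | (2R,3S,4R)-2-{3,4,5-trihydroxy-2-[(2R,3S,4S)-3,7-dihydroxy-2-(3,4,5-trihydroxyphenyl)-3,4-dihydro-2H-chromen-4-yl]phenyl}-3,4-dihydro-2H-chromene-3,4,7-triol | Oc1ccc2c(c1)O[C@H](c1cc(O)c(O)c(O)c1)[C@@H](O)[C@@H]2c1c([C@H]2Oc3cc(O)ccc3[C@@H](O)[C@@H]2O)cc(O)c(O)c1O | target

## Step count and risks

Total steps: 7. Longest linear sequence: 7 (1 → 2 → 4 → 5 → 6 → 9 → 10 → 11).

**Step 5 (most likely to fail).** The risks are:
- 1,2-aroyl shift of 5 in place of ring closure;
- formaldehyde from the MOM groups alkylating the electron-rich arenes;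
- arylation of 6 at C4 before its ring has closed, which would lose the 4α control;
- self-condensation of 8 through its ring A, higher oligomers, and some 4β epimer.

The fallback sets out from 5 and separates the events. BnSH/SnCl4 (CH2Cl2, −20 °C) opens the oxirane at the benzylic carbon and removes the MOM group, giving the β-benzylsulfanyl α-hydroxy ketone F1. AgBF4 (CH2Cl2, 0 °C) then closes ring C through the thiophilically generated benzylic cation to give 7, which is isolated. NaBH4 reduces one quarter of 7 to 8. TMSOTf (CH2Cl2, −40 °C) couples 8 with three equivalents of 7, and the route is rejoined at 9. Here the two rings form separately.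

**Step 3.** The hindered, electron-rich 2'-alkoxychalcone may react slowly or with mediocre ee. The fallback sets out from 4. NaBH4/CeCl3·7H2O gives the racemic allylic alcohol F2. Sharpless kinetic-resolution epoxidation (Ti(OiPr)4, L-(+)-diisopropyl tartrate, TBHP, 4 Å sieves, CH2Cl2, −20 °C) converts the fast-reacting enantiomer into 6 with the (2S,3S)-oxirane; this is the same facial sense as (2S,3S)-3-phenylglycidol from cinnamyl alcohol. The unreacted enantiomer is returned to 4 with MnO2. Dess–Martin oxidation of three quarters of this 6 gives 5, so the route is rejoined at 6 and 5.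

**Step 7.** Reduction of the free polyphenol may give 3,4-cis diol, and the product is sensitive to acid and air. The fallback sets out from 9 and reverses the order. NaBH4 (THF/EtOH, 0 °C) reduces the ketone while all phenols are still benzylated, giving the octa-O-benzyl 3,4-trans diol F3, which can be purified on silica. Hydrogenolysis (H2, Pd(OH)2/C, EtOAc/MeOH with a trace of Et3N to protect the benzylic 4-OH) then gives 11 directly.

## Further compounds

F1 | step 5 | (2S,3RS)-3-(benzylsulfanyl)-1-[4-(benzyloxy)-2-hydroxyphenyl]-2-hydroxy-3-[3,4,5-tris(benzyloxy)phenyl]propan-1-one | Oc1cc(OCc2ccccc2)ccc1C(=O)[C@H](O)C(SCc1ccccc1)c1cc(OCc2ccccc2)c(OCc2ccccc2)c(OCc2ccccc2)c1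
F2 | step 3 | rac-(E)-1-[4-(benzyloxy)-2-(methoxymethoxy)phenyl]-3-[3,4,5-tris(benzyloxy)phenyl]prop-2-en-1-ol | COCOc1cc(OCc2ccccc2)ccc1C(O)/C=C/c1cc(OCc2ccccc2)c(OCc2ccccc2)c(OCc2ccccc2)c1
F3 | step 7 | (2R,3S,4R)-7-(benzyloxy)-2-{3,4,5-tris(benzyloxy)-2-[(2R,3S,4S)-7-(benzyloxy)-3-hydroxy-2-[3,4,5-tris(benzyloxy)phenyl]-3,4-dihydro-2H-chromen-4-yl]phenyl}-3,4-dihydro-2H-chromene-3,4-diol | c1ccccc1COc1ccc2c(c1)O[C@H](c1cc(OCc3ccccc3)c(OCc3ccccc3)c(OCc3ccccc3)c1)[C@@H](O)[C@@H]2c1c([C@H]2Oc3cc(OCc4ccccc4)ccc3[C@@H](O)[C@@H]2O)cc(OCc2ccccc2)c(OCc2ccccc2)c1OCc1ccccc1
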